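**Retrosynthetic overview**

1. The target comes from its 7-O-triisopropylsilyl ether, and that quinone comes from a thermal four-to-six ring expansion of a 4-alkynyl-4-hydroxy-2,3-dimethoxycyclobutenone (quinone ring formed last).
2. The cyclobutenone comes from dimethyl squarate and the lithium acetylide of an (S)-3-ethynylchroman, made from the chroman-3-carbaldehyde through its dibromoolefin.
3. The pyran ring of the chroman (formed first) comes from a palladium-catalysed intramolecular C–O coupling of a 2-bromoaryl primary alcohol; C3 is set by auxiliary-controlled benzyloxymethylation of an N-(3-arylpropanoyl)oxazolidinone.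
4. The aryl unit comes from syringaldehyde by silylation, bromination and Meldrum's acid homologation.
5. Enabling feature: in the quinone ring, C1(=O)–C2(OMe)=C3(OMe)–C4(=O) is the intact carbon square of dimethyl squarate, and C5 (bearing chroman C3) with C6–H is a terminal alkyne; the square is symmetric, so insertion at either carbonyl gives the same ring, and C6–H comes from the cyclobutenol O–H.

Key step: step 12

Remark on the chemistry: the target is read as the (3S)-chroman; 19 (and F3 of a fallback) should form as both epimers at the carbinol carbon, which is destroyed in the ring expansion, so that center carries no configuration in the SMILES.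

**Route**

Step 1
Reactants: 1 syringaldehyde (4-hydroxy-3,5-dimethoxybenzaldehyde)
Product: 2 3,5-dimethoxy-4-[(triisopropylsilyl)oxy]benzaldehyde
Conditions: TIPSCl, imidazole, DMF, rt
Reagents that add atoms: triisopropylsilyl chloride, CC(C)[Si](Cl)(C(C)C)C(C)C
Why: O-silylation of the acidic phenol should proceed cleanly, and the hindered aryl TIPS ether is chosen because it should tolerate NBS, buffered formic acid, TiCl4, hydride, Cs2CO3, hydrogenolysis, n-BuLi and 140 °C and still leave with buffered fluoride at the end.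

Step 2
Reactants: 2 3,5-dimethoxy-4-[(triisopropylsilyl)oxy]benzaldehyde
Product: 3 2-bromo-3,5-dimethoxy-4-[(triisopropylsilyl)oxy]benzaldehyde
Conditions: NBS, MeCN, rt
Reagents that add atoms: N-bromosuccinimide, O=C1CCC(=O)N1Br
Why: Electrophilic aromatic bromination should occur at C2, one of the two equivalent free positions, each ortho to one methoxy group and para to the other, as is usual for 3,4,5-trialkoxybenzaldehydes.

Step 3
Reactants: 3 2-bromo-3,5-dimethoxy-4-[(triisopropylsilyl)oxy]benzaldehyde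
Product: 6 3-{2-bromo-3,5-dimethoxy-4-[(triisopropylsilyl)oxy]phenyl}propanoic acid, via arylidene Meldrum's acid 4 (not isolated), via arylmethyl Meldrum's acid 5 (not isolated)
Conditions: Meldrum's acid, HCO2H/Et3N (5:2), 95 °C
Reagents that add atoms: Meldrum's acid, CC1(C)OC(=O)CC(=O)O1
Why: Tandem Knoevenagel condensation, conjugate hydride transfer from formate and hydrolysis–decarboxylation should give the dihydrocinnamic acid in one pot without a metal, so the aryl bromide is not reduced.

Step 4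
Reactants: 6 3-{2-bromo-3,5-dimethoxy-4-[(triisopropylsilyl)oxy]phenyl}propanoic acid, 7 (4R)-4-benzyl-1,3-oxazolidin-2-one
Product: 9 (4R)-4-benzyl-3-(3-{2-bromo-3,5-dimethoxy-4-[(triisopropylsilyl)oxy]phenyl}propanoyl)-1,3-oxazolidin-2-one, via mixed pivalic anhydride 8 (not isolated)
Conditions: PivCl, Et3N, THF, −20 °C; then LiCl, 7, −20 °C to rt
Reagents that add atoms: none
Why: N-acylation of the oxazolidinone through the mixed pivalic anhydride (LiCl/Et3N activation of the N–H) is the standard way to load the auxiliary and creates no stereocenter.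

Step 5
Reactants: 9 (4R)-4-benzyl-3-(3-{2-bromo-3,5-dimethoxy-4-[(triisopropylsilyl)oxy]phenyl}propanoyl)-1,3-oxazolidin-2-one
Product: 11 (4R)-4-benzyl-3-[(2S)-2-[(benzyloxy)methyl]-3-{2-bromo-3,5-dimethoxy-4-[(triisopropylsilyl)oxy]phenyl}propanoyl]-1,3-oxazolidin-2-one, via chlorotitanium enolate 10 (not isolated)
Conditions: TiCl4, i-Pr2NEt, CH2Cl2, 0 °C; then BnOCH2Cl, 0 °C
Reagents that add atoms: benzyl chloromethyl ether, ClCOCc1ccccc1
Why: Evans auxiliary alkylation, in which the chelated chlorotitanium Z-enolate is attacked by the oxocarbenium-like electrophile on the face opposite the C4 benzyl group of the (R)-auxiliary, should set the new center as (2S).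

Step 6
Reactants: 11 (4R)-4-benzyl-3-[(2S)-2-[(benzyloxy)methyl]-3-{2-bromo-3,5-dimethoxy-4-[(triisopropylsilyl)oxy]phenyl}propanoyl]-1,3-oxazolidin-2-one
Product: 12 (2R)-3-(benzyloxy)-2-({2-bromo-3,5-dimethoxy-4-[(triisopropylsilyl)oxy]phenyl}methyl)propan-1-ol
Conditions: LiBH4, MeOH (1 equiv), Et2O, 0 °C
Reagents that add atoms: none
Why: Reductive cleavage of the auxiliary with LiBH4 reduces the exocyclic imide carbonyl without enolising the α-center, so the configuration is kept (the descriptor becomes R only through the priority change) and auxiliary 7 is recovered.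

Step 7
Reactants: 12 (2R)-3-(benzyloxy)-2-({2-bromo-3,5-dimethoxy-4-[(triisopropylsilyl)oxy]phenyl}methyl)propan-1-ol
Product: 13 (3S)-3-[(benzyloxy)methyl]-6,8-dimethoxy-7-[(triisopropylsilyl)oxy]-3,4-dihydro-2H-chromene
Conditions: Pd(OAc)2 (5 mol %), 2-(di-tert-butylphosphino)-1,1'-binaphthyl (6 mol %), Cs2CO3, toluene, 80 °C
Reagents that add atoms: none
Why: Intramolecular Buchwald–Hartwig etherification (oxidative addition of zerovalent palladium into the C–Br bond, alkoxide binding, C–O reductive elimination from the bulky biarylphosphine complex) should close the six-membered pyran ring, the stereocenter being β to the reacting oxygen and untouched.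

Step 8
Reactants: 13 (3S)-3-[(benzyloxy)methyl]-6,8-dimethoxy-7-[(triisopropylsilyl)oxy]-3,4-dihydro-2H-chromene
Product: 14 {(3S)-6,8-dimethoxy-7-[(triisopropylsilyl)oxy]-3,4-dihydro-2H-chromen-3-yl}methanol
Conditions: H2 (1 atm), Pd/C (palladium on carbon), EtOAc/EtOH, rt
Reagents that add atoms: none
Why: Hydrogenolysis of the primary benzyl ether should leave the aryl silyl ether, the aryl methyl ethers and the non-benzylic C–O bonds of the chroman intact.

Step 9
Reactants: 14 {(3S)-6,8-dimethoxy-7-[(triisopropylsilyl)oxy]-3,4-dihydro-2H-chromen-3-yl}methanol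
Product: 15 (3R)-6,8-dimethoxy-7-[(triisopropylsilyl)oxy]-3,4-dihydro-2H-chromene-3-carbaldehyde
Conditions: Dess–Martin periodinane, CH2Cl2, 0 °C to rt
Reagents that add atoms: none
Why: Dess–Martin oxidation under non-basic conditions should give the α-branched aldehyde without epimerisation (the descriptor becomes R only through the priority change), and the aldehyde is used at once.

Step 10
Reactants: 15 (3R)-6,8-dimethoxy-7-[(triisopropylsilyl)oxy]-3,4-dihydro-2H-chromene-3-carbaldehyde
Product: 16 (3S)-3-(2,2-dibromoethenyl)-6,8-dimethoxy-7-[(triisopropylsilyl)oxy]-3,4-dihydro-2H-chromene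
Conditions: CBr4, PPh3, Zn, CH2Cl2, rt; then 15, 0 °C to rt
Reagents that add atoms: carbon tetrabromide, BrC(Br)(Br)Br
Why: Corey–Fuchs dibromoolefination (Wittig reaction of Ph3P=CBr2 pre-formed with zinc) is non-basic and should leave the α-stereocenter unchanged.

Step 11
Reactants: 16 (3S)-3-(2,2-dibromoethenyl)-6,8-dimethoxy-7-[(triisopropylsilyl)oxy]-3,4-dihydro-2H-chromene, 17 dimethyl squarate (3,4-dimethoxycyclobut-3-ene-1,2-dione)
Product: 19 4-({(3S)-6,8-dimethoxy-7-[(triisopropylsilyl)oxy]-3,4-dihydro-2H-chromen-3-yl}ethynyl)-4-hydroxy-2,3-dimethoxycyclobut-2-en-1-one, via lithium acetylide 18 (not isolated)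
Conditions: n-BuLi (2.0 equiv), THF, −78 to 0 °C; then added to 17 (1.5 equiv), THF, −78 °C; aq NH4Cl
Reagents that add atoms: none
Why: Bromine–lithium exchange, Fritsch–Buttenberg–Wiechell rearrangement and deprotonation (second stage of the Corey–Fuchs sequence) give the lithium acetylide, which should add 1,2 to one of the two equivalent carbonyl groups of excess dimethyl squarate at −78 °C, the new carbinol center forming without control and without consequence.

Step 12
Reactants: 19 4-({(3S)-6,8-dimethoxy-7-[(triisopropylsilyl)oxy]-3,4-dihydro-2H-chromen-3-yl}ethynyl)-4-hydroxy-2,3-dimethoxycyclobut-2-en-1-one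
Product: 22 5-{(3S)-6,8-dimethoxy-7-[(triisopropylsilyl)oxy]-3,4-dihydro-2H-chromen-3-yl}-2,3-dimethoxycyclohexa-2,5-diene-1,4-dione, via enynyl ketene 20 (not isolated), via aryl phenoxyl diradical 21 (not isolated)
Conditions: p-xylene (degassed, 0.01 M), 138 °C
Reagents that add atoms: none
Why: Heating should open the cyclobutenone by conrotatory 4π electrocyclic cleavage of the C1–C4 bond with the hydroxyl group rotating outward, so that the alkynyl group lies cis to the ketene in 20; the ketene carbon then bonds to the remote alkyne carbon to give the six-membered diradical 21 (phenoxyl oxygen plus a σ-radical on the former inner alkyne carbon), and transfer of the hydroxyl hydrogen to that carbon gives the quinone directly at its final oxidation level. The closest known reaction is the Moore rearrangement of 4-alkynyl-4-hydroxycyclobutenones to 1,4-benzoquinones, in which alkyl-substituted alkynes on the dimethyl squarate core are standard substrates. The carbocycle closes in the 6-endo-dig mode (new bond between the future quinone C4 and C5), enlarging the four-membered ring by the two alkyne carbons. No stereocenter is formed: the carbinol center is planarised, and C3 of the chroman takes no part, since the σ-radical can reach only the C2 and C4 methylene hydrogens through a six-membered transition state and the medium is neutral. The step needs six- over five-membered closure (5-exo-dig would give an alkylidenecyclopentenedione), which the non-radical-stabilising secondary alkyl substituent on the alkyne should secure, while regiochemistry cannot go wrong because both halves of the squarate unit are equivalent. High dilution and degassing should suppress intermolecular reactions of the diradical.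

Step 13
Reactants: 22 5-{(3S)-6,8-dimethoxy-7-[(triisopropylsilyl)oxy]-3,4-dihydro-2H-chromen-3-yl}-2,3-dimethoxycyclohexa-2,5-diene-1,4-dione
Product: 23 5-[(3S)-7-hydroxy-6,8-dimethoxy-3,4-dihydro-2H-chromen-3-yl]-2,3-dimethoxycyclohexa-2,5-diene-1,4-dione (CNP0121136.1)
Conditions: TBAF, AcOH (1:1), THF, 0 °C
Reagents that add atoms: none
Why: Fluoride-induced desilylation of the aryl silyl ether, buffered with AcOH so that neither the phenoxide nor the base-sensitive quinone can enolise C3–H to a quinone methide, should release the phenol with the stereocenter retained.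

**Compound list**

1 | syringaldehyde (4-hydroxy-3,5-dimethoxybenzaldehyde) | COc1cc(C=O)cc(OC)c1O | starting material
2 | 3,5-dimethoxy-4-[(triisopropylsilyl)oxy]benzaldehyde | COc1cc(C=O)cc(OC)c1O[Si](C(C)C)(C(C)C)C(C)C | intermediate
3 | 2-bromo-3,5-dimethoxy-4-[(triisopropylsilyl)oxy]benzaldehyde | COc1cc(C=O)c(Br)c(OC)c1O[Si](C(C)C)(C(C)C)C(C)C | intermediate
4 | 5-({2-bromo-3,5-dimethoxy-4-[(triisopropylsilyl)oxy]phenyl}methylidene)-2,2-dimethyl-1,3-dioxane-4,6-dione (arylidene Meldrum's acid) | COc1cc(C=C2C(=O)OC(C)(C)OC2=O)c(Br)c(OC)c1O[Si](C(C)C)(C(C)C)C(C)C | intermediate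
5 | 5-({2-bromo-3,5-dimethoxy-4-[(triisopropylsilyl)oxy]phenyl}methyl)-2,2-dimethyl-1,3-dioxane-4,6-dione (arylmethyl Meldrum's acid) | COc1cc(CC2C(=O)OC(C)(C)OC2=O)c(Br)c(OC)c1O[Si](C(C)C)(C(C)C)C(C)C | intermediate
6 | 3-{2-bromo-3,5-dimethoxy-4-[(triisopropylsilyl)oxy]phenyl}propanoic acid | COc1cc(CCC(=O)O)c(Br)c(OC)c1O[Si](C(C)C)(C(C)C)C(C)C | intermediate
7 | (4R)-4-benzyl-1,3-oxazolidin-2-one | O=C1N[C@H](Cc2ccccc2)CO1 | starting material
8 | mixed anhydride of 6 with pivalic acid | COc1cc(CCC(=O)OC(=O)C(C)(C)C)c(Br)c(OC)c1O[Si](C(C)C)(C(C)C)C(C)C | intermediate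
9 | (4R)-4-benzyl-3-(3-{2-bromo-3,5-dimethoxy-4-[(triisopropylsilyl)oxy]phenyl}propanoyl)-1,3-oxazolidin-2-one | COc1cc(CCC(=O)N2[C@H](Cc3ccccc3)COC2=O)c(Br)c(OC)c1O[Si](C(C)C)(C(C)C)C(C)C | intermediate
10 | trichlorotitanium Z-enolate of 9 | Cl[Ti](Cl)(Cl)O/C(=C\Cc1cc(OC)c(O[Si](C(C)C)(C(C)C)C(C)C)c(OC)c1Br)N2[C@H](Cc3ccccc3)COC2=O | intermediate
11 | (4R)-4-benzyl-3-[(2S)-2-[(benzyloxy)methyl]-3-{2-bromo-3,5-dimethoxy-4-[(triisopropylsilyl)oxy]phenyl}propanoyl]-1,3-oxazolidin-2-one | c1ccccc1COC[C@H](Cc2cc(OC)c(O[Si](C(C)C)(C(C)C)C(C)C)c(OC)c2Br)C(=O)N3[C@H](Cc4ccccc4)COC3=O | intermediate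
12 | (2R)-3-(benzyloxy)-2-({2-bromo-3,5-dimethoxy-4-[(triisopropylsilyl)oxy]phenyl}methyl)propan-1-ol | c1ccccc1COC[C@H](Cc2cc(OC)c(O[Si](C(C)C)(C(C)C)C(C)C)c(OC)c2Br)CO | intermediate
13 | (3S)-3-[(benzyloxy)methyl]-6,8-dimethoxy-7-[(triisopropylsilyl)oxy]-3,4-dihydro-2H-chromene | c1ccccc1COC[C@H]2COc3c(cc(OC)c(O[Si](C(C)C)(C(C)C)C(C)C)c3OC)C2 | intermediate
14 | {(3S)-6,8-dimethoxy-7-[(triisopropylsilyl)oxy]-3,4-dihydro-2H-chromen-3-yl}methanol | OC[C@H]1COc2c(cc(OC)c(O[Si](C(C)C)(C(C)C)C(C)C)c2OC)C1 | intermediate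
15 | (3R)-6,8-dimethoxy-7-[(triisopropylsilyl)oxy]-3,4-dihydro-2H-chromene-3-carbaldehyde | O=C[C@H]1COc2c(cc(OC)c(O[Si](C(C)C)(C(C)C)C(C)C)c2OC)C1 | intermediate
16 | (3S)-3-(2,2-dibromoethenyl)-6,8-dimethoxy-7-[(triisopropylsilyl)oxy]-3,4-dihydro-2H-chromene | BrC(Br)=C[C@H]1COc2c(cc(OC)c(O[Si](C(C)C)(C(C)C)C(C)C)c2OC)C1 | intermediate
17 | dimethyl squarate (3,4-dimethoxycyclobut-3-ene-1,2-dione) | COC1=C(OC)C(=O)C1=O | starting material
18 | lithium acetylide of (3S)-3-ethynyl-6,8-dimethoxy-7-[(triisopropylsilyl)oxy]-3,4-dihydro-2H-chromene | [Li]C#C[C@H]1COc2c(cc(OC)c(O[Si](C(C)C)(C(C)C)C(C)C)c2OC)C1 | intermediate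
19 | 4-({(3S)-6,8-dimethoxy-7-[(triisopropylsilyl)oxy]-3,4-dihydro-2H-chromen-3-yl}ethynyl)-4-hydroxy-2,3-dimethoxycyclobut-2-en-1-one (both epimers at the carbinol carbon) | COC1=C(OC)C(O)(C#C[C@H]2COc3c(cc(OC)c(O[Si](C(C)C)(C(C)C)C(C)C)c3OC)C2)C1=O | intermediate
20 | (3Z)-6-{(3S)-6,8-dimethoxy-7-[(triisopropylsilyl)oxy]-3,4-dihydro-2H-chromen-3-yl}-4-hydroxy-2,3-dimethoxyhexa-1,3-dien-5-yn-1-one (enynyl ketene) | O=C=C(OC)/C(OC)=C(/O)C#C[C@H]1COc2c(cc(OC)c(O[Si](C(C)C)(C(C)C)C(C)C)c2OC)C1 | intermediate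
21 | 6-{(3S)-6,8-dimethoxy-7-[(triisopropylsilyl)oxy]-3,4-dihydro-2H-chromen-3-yl}-4-hydroxy-2,3-dimethoxyphenoxyl carrying a σ-radical at C5 (diradical) | [O]c1c(OC)c(OC)c(O)[c]c1[C@H]2COc3c(cc(OC)c(O[Si](C(C)C)(C(C)C)C(C)C)c3OC)C2 | intermediate
22 | 5-{(3S)-6,8-dimethoxy-7-[(triisopropylsilyl)oxy]-3,4-dihydro-2H-chromen-3-yl}-2,3-dimethoxycyclohexa-2,5-diene-1,4-dione | COC1=C(OC)C(=O)C([C@H]2COc3c(cc(OC)c(O[Si](C(C)C)(C(C)C)C(C)C)c3OC)C2)=CC1=O | intermediate
23 | 5-[(3S)-7-hydroxy-6,8-dimethoxy-3,4-dihydro-2H-chromen-3-yl]-2,3-dimethoxycyclohexa-2,5-diene-1,4-dione (CNP0121136.1) | COC1=C(OC)C(=O)C([C@H]2COc3c(cc(OC)c(O)c3OC)C2)=CC1=O | target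

**Step count and risks**

Total step count: 13. Longest linear sequence: 13 steps (from 1 to 23; 7 and 17 are bought).

Steps most likely to fail:

1. Step 12 (ring expansion). The diradical may divert into five-membered closure, into intermolecular radical coupling, or into hydrogen abstraction from the chroman methylene groups, so that little quinone forms. The fallback replaces the diradical path by a closed-shell one and sets out from 15. Takai olefination (CHI3, CrCl2, THF, 0 °C) should give (3S)-3-[(E)-2-iodoethenyl]-6,8-dimethoxy-7-[(triisopropylsilyl)oxy]-3,4-dihydro-2H-chromene F1. Iodine–lithium exchange (t-BuLi, 2 equiv, THF, −78 °C) gives the corresponding (E)-alkenyllithium F2, which is added to 17 at −78 °C to give the 4-alkenyl-4-hydroxy-2,3-dimethoxycyclobutenone F3. Heating F3 in toluene at 110 °C (4π ring opening, 6π electrocyclisation, tautomerisation) should give the 5-chromanyl-2,3-dimethoxybenzene-1,4-diol F4, and oxidation with Ag2O (Et2O, rt) comes back to the route at 22.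

2. Step 7 (C–O cyclisation). β-Hydride elimination from the palladium alkoxide may outpace C–O reductive elimination at the hindered, electron-rich aryl center, which would reduce the C–Br bond and oxidise the alcohol. The fallback forms the ring by an SN2-type O-alkylation instead and sets out from 12. Miyaura borylation (B2pin2, Pd(dppf)Cl2, KOAc, dioxane, 90 °C) should give the aryl pinacol boronate F5. Oxidation (NaBO3, THF/H2O, rt) gives 6-[(2R)-3-(benzyloxy)-2-(hydroxymethyl)propyl]-2,4-dimethoxy-3-[(triisopropylsilyl)oxy]phenol F6, and intramolecular Mitsunobu etherification (PPh3, DIAD, THF, 0 °C to rt) comes back to the route at 13.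

3. Step 11 (telescoped acetylide formation and addition). Incomplete carbenoid rearrangement or leftover butyllithium would leave competing nucleophiles that add to the squarate, and double addition is possible. The fallback makes and purifies the alkyne first and sets out from 15. Colvin homologation with lithiated trimethylsilyldiazomethane (Me3SiCHN2, n-BuLi, THF, −78 °C to rt) should give (3S)-3-ethynyl-6,8-dimethoxy-7-[(triisopropylsilyl)oxy]-3,4-dihydro-2H-chromene F7. Exactly one equivalent of n-BuLi (THF, −78 °C) then gives 18, which is added to 17 as before, coming back to the route at 19.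

**Further compounds**

F1 | step 12 | (3S)-3-[(E)-2-iodoethenyl]-6,8-dimethoxy-7-[(triisopropylsilyl)oxy]-3,4-dihydro-2H-chromene | I/C=C/[C@H]1COc2c(cc(OC)c(O[Si](C(C)C)(C(C)C)C(C)C)c2OC)C1
F2 | step 12 | (E)-2-{(3S)-6,8-dimethoxy-7-[(triisopropylsilyl)oxy]-3,4-dihydro-2H-chromen-3-yl}ethenyllithium | [Li]/C=C/[C@H]1COc2c(cc(OC)c(O[Si](C(C)C)(C(C)C)C(C)C)c2OC)C1
F3 | step 12 | 4-[(E)-2-{(3S)-6,8-dimethoxy-7-[(triisopropylsilyl)oxy]-3,4-dihydro-2H-chromen-3-yl}ethenyl]-4-hydroxy-2,3-dimethoxycyclobut-2-en-1-one (both epimers at the carbinol carbon) | COC1=C(OC)C(O)(/C=C/[C@H]2COc3c(cc(OC)c(O[Si](C(C)C)(C(C)C)C(C)C)c3OC)C2)C1=O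
F4 | step 12 | 5-{(3S)-6,8-dimethoxy-7-[(triisopropylsilyl)oxy]-3,4-dihydro-2H-chromen-3-yl}-2,3-dimethoxybenzene-1,4-diol | COc1c(OC)c(O)c([C@H]2COc3c(cc(OC)c(O[Si](C(C)C)(C(C)C)C(C)C)c3OC)C2)cc1O
F5 | step 7 | (2R)-3-(benzyloxy)-2-({3,5-dimethoxy-2-(4,4,5,5-tetramethyl-1,3,2-dioxaborolan-2-yl)-4-[(triisopropylsilyl)oxy]phenyl}methyl)propan-1-ol | c1ccccc1COC[C@H](Cc2cc(OC)c(O[Si](C(C)C)(C(C)C)C(C)C)c(OC)c2B3OC(C)(C)C(C)(C)O3)CO
F6 | step 7 | 6-[(2R)-3-(benzyloxy)-2-(hydroxymethyl)propyl]-2,4-dimethoxy-3-[(triisopropylsilyl)oxy]phenol | c1ccccc1COC[C@H](Cc2cc(OC)c(O[Si](C(C)C)(C(C)C)C(C)C)c(OC)c2O)CO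
F7 | step 11 | (3S)-3-ethynyl-6,8-dimethoxy-7-[(triisopropylsilyl)oxy]-3,4-dihydro-2H-chromene | C#C[C@H]1COc2c(cc(OC)c(O[Si](C(C)C)(C(C)C)C(C)C)c2OC)C1
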